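**Plan**
- Retrosynthesis: the quinone is cut back to its hydroquinone tetra-acetate; the bond between C6 of ring B and the vanillyl CH2 is cut to a 5,8-dihydronaphthalene and vanillin acetate; ring B is cut by a retro-Diels–Alder reaction into 2-methoxy-1,4-benzoquinone (ring A) and an (E)-1-aryl-2-methylbutadiene; the diene goes back to vanillin by two olefinations.
- Forward: two Wittig reactions give the diene, the Diels–Alder reaction builds ring B on ring A at the dihydro level and fixes the 2-OMe/8-aryl relationship, and enolization–acetylation locks ring A as a hydroquinone diacetate.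
- Enabling feature: ring B before aromatization holds an isolated C6=C7 alkene whose C7 methyl makes C6 the nucleophilic (Markovnikov) carbon, and its two hydrogens beyond the aromatic level (one each at C5 and C8) are exactly what an aldehyde carbon needs to become CH2 plus water.
- The union with vanillin acetate is therefore a redox-neutral carbonyl-ene reaction followed by dehydrative aromatization of ring B; methanolysis and FeCl3 oxidation then release the quinone.
- Stereochemistry: the target has no stereocentre; the centres of the cycloadduct (C4a, C8, C8a) and of the ene adduct are transient and erased in steps 4 and 5; the E geometry of the diene comes from the stabilized ylide.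

Key step: step 5

Assumption: 2-methoxy-1,4-benzoquinone, vanillin acetate and 2-(triphenylphosphoranylidene)propanal are taken as commercial.

**Step 1**
Reactants: 1 vanillin; 2 2-(triphenylphosphoranylidene)propanal
Product: 3 (E)-3-(4-hydroxy-3-methoxyphenyl)-2-methylprop-2-enal
Conditions: toluene, 110 °C
Reagents that add atoms: none
Why: Wittig olefination with a formyl-stabilized ylide should give the (E)-trisubstituted enal, and the conjugated, α-branched product is less electrophilic than vanillin, so a second homologation should not compete.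

**Step 2**
Reactants: 3 (E)-3-(4-hydroxy-3-methoxyphenyl)-2-methylprop-2-enal
Product: 4 2-methoxy-4-[(1E)-2-methylbuta-1,3-dien-1-yl]phenol
Conditions: Ph3PCH3Br (2.5 equiv), KOtBu (2.5 equiv), THF, 0 to 23 °C; aq NH4Cl; product stored cold with BHT
Reagents that add atoms: methyltriphenylphosphonium bromide, C[P+](c1ccccc1)(c1ccccc1)c1ccccc1.[Br-]
Why: Wittig methylenation, in which one equivalent of base is spent on the phenol and the non-stabilized ylide adds 1,2 to the enal without touching the existing E double bond.

**Step 3**
Reactants: 4 2-methoxy-4-[(1E)-2-methylbuta-1,3-dien-1-yl]phenol; 5 2-methoxy-1,4-benzoquinone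
Product: 6 8-(4-hydroxy-3-methoxyphenyl)-2-methoxy-7-methyl-4a,5,8,8a-tetrahydronaphthalene-1,4-dione (racemic, H-4a, H-8 and H-8a on one face)
Conditions: toluene, 80 °C, dark, BHT (cat.)
Reagents that add atoms: none
Why: thermal Diels–Alder reaction at the unsubstituted double bond of 5; the carbonyl next to the OMe-bearing carbon is the stronger acceptor (the other is a vinylogous ester), so the CH2 terminus of the diene bonds to the carbon β to it and the aryl-bearing carbon ends next to that carbonyl, while the endo transition state sets the all-cis relative configuration, which is erased later.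

**Step 4**
Reactants: 6 the Diels–Alder adduct
Product: 7 8-(4-acetoxy-3-methoxyphenyl)-2-methoxy-7-methyl-5,8-dihydronaphthalene-1,4-diyl diacetate (racemic at C8)
Conditions: Ac2O, pyridine, DMAP (cat.), 23 °C
Reagents that add atoms: acetic anhydride, CC(=O)OC(C)=O
Why: double enolization of the ene-dione to the hydroquinone (aromatization of ring A) with acetylation in the same flask is a standard fate of quinone Diels–Alder adducts; the phenol is acetylated as well and the isolated C6=C7 bond should stay in place because pyridine is too weak a base to deprotonate C5 or C8.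

**Step 5**
Reactants: 7 8-(4-acetoxy-3-methoxyphenyl)-2-methoxy-7-methyl-5,8-dihydronaphthalene-1,4-diyl diacetate; 8 vanillin acetate (4-formyl-2-methoxyphenyl acetate)
Product: 10 6-(4-acetoxy-3-methoxybenzyl)-8-(4-acetoxy-3-methoxyphenyl)-2-methoxy-7-methylnaphthalene-1,4-diyl diacetate, via homoallylic alcohol 9 (not isolated)
Conditions: Me2AlCl (3 equiv), CH2Cl2, −78 to 0 °C; then CF3CO2H (20 equiv), 0 to 23 °C; 1 M HCl work-up
Reagents that add atoms: none
Why: Proposed new method: the Me2AlCl-bound aldehyde 8 should attack C6 of the C6=C7 alkene of ring B in a carbonyl-ene reaction (closest known type: the Me2AlCl-mediated ene reaction of aldehydes with trisubstituted alkenes), with positive charge developing on the methyl-bearing C7 and the doubly benzylic H-8 being transferred to give the aluminium alkoxide of 9. Acid should then ionize the benzylic C–O bond, the cation should lose H-6 to give an exocyclic benzylidene, and a proton shift from C5 to the benzylic carbon, driven by aromatization of ring B, should deliver the C6–CH2Ar bond at the correct oxidation level without external oxidant or reductant (closest known type: the acid-mediated isoaromatization of 2-benzylidene-1-tetralones to 2-benzyl-1-naphthols). No ring is closed; ring B is aromatized. The centres at C6, C8 and the carbinol carbon are transient and all erased, so no stereocontrol is needed. Regioselectivity for C6 over C7 follows from Markovnikov attack on the trisubstituted alkene, and chemoselectivity over Friedel–Crafts attack follows from the acetate groups, which should lower the nucleophilicity of ring A and of both guaiacyl rings below that of the alkene. The aprotic, proton-scavenging Me2AlCl is chosen to suppress acid-catalysed migration of the C6=C7 bond into conjugation before the C–C bond is formed.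

**Step 6**
Reactants: 10 6-(4-acetoxy-3-methoxybenzyl)-8-(4-acetoxy-3-methoxyphenyl)-2-methoxy-7-methylnaphthalene-1,4-diyl diacetate
Product: 12 larreantin, via hydroquinone 11 (not isolated)
Conditions: K2CO3 (5 equiv), degassed MeOH, 23 °C, argon; 1 M HCl to pH 3; then FeCl3 (2.2 equiv), MeOH/H2O, 0 °C
Reagents that add atoms: none
Why: base-mediated methanolysis should remove the four aryl acetates (methoxide can only exchange the 2-OMe group degenerately), and FeCl3 oxidation of the electron-rich naphthalene-1,4-diol to the 1,4-quinone is standard, with an oxidant too weak to attack the guaiacyl phenols under these conditions.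

**Compound list**
1 | vanillin (4-hydroxy-3-methoxybenzaldehyde) | O=Cc1ccc(O)c(OC)c1 | starting material
2 | 2-(triphenylphosphoranylidene)propanal | CC(C=O)=P(c1ccccc1)(c1ccccc1)c1ccccc1 | starting material
3 | (E)-3-(4-hydroxy-3-methoxyphenyl)-2-methylprop-2-enal | O=C/C(C)=C/c1ccc(O)c(OC)c1 | intermediate
4 | 2-methoxy-4-[(1E)-2-methylbuta-1,3-dien-1-yl]phenol | C=C/C(C)=C/c1ccc(O)c(OC)c1 | intermediate
5 | 2-methoxy-1,4-benzoquinone | COC1=CC(=O)C=CC1=O | starting material
6 | 8-(4-hydroxy-3-methoxyphenyl)-2-methoxy-7-methyl-4a,5,8,8a-tetrahydronaphthalene-1,4-dione, racemic, H-4a/H-8/H-8a all cis (one enantiomer drawn) | COC1=CC(=O)[C@H]2CC=C(C)[C@@H](c3ccc(O)c(OC)c3)[C@H]2C1=O | intermediate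
7 | 8-(4-acetoxy-3-methoxyphenyl)-2-methoxy-7-methyl-5,8-dihydronaphthalene-1,4-diyl diacetate, racemic at C8 | COc1cc(OC(C)=O)c2c(c1OC(C)=O)C(c1ccc(OC(C)=O)c(OC)c1)C(C)=CC2 | intermediate
8 | vanillin acetate (4-formyl-2-methoxyphenyl acetate) | CC(=O)Oc1ccc(C=O)cc1OC | starting material
9 | 8-(4-acetoxy-3-methoxyphenyl)-6-[(4-acetoxy-3-methoxyphenyl)(hydroxy)methyl]-2-methoxy-7-methyl-5,6-dihydronaphthalene-1,4-diyl diacetate, mixture of diastereomers, formed as its aluminium alkoxide | COc1cc(OC(C)=O)c2c(c1OC(C)=O)C(c1ccc(OC(C)=O)c(OC)c1)=C(C)C(C(O)c1ccc(OC(C)=O)c(OC)c1)C2 | intermediate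
10 | 6-(4-acetoxy-3-methoxybenzyl)-8-(4-acetoxy-3-methoxyphenyl)-2-methoxy-7-methylnaphthalene-1,4-diyl diacetate | COc1cc(OC(C)=O)c2cc(Cc3ccc(OC(C)=O)c(OC)c3)c(C)c(-c3ccc(OC(C)=O)c(OC)c3)c2c1OC(C)=O | intermediate
11 | 6-(4-hydroxy-3-methoxybenzyl)-8-(4-hydroxy-3-methoxyphenyl)-2-methoxy-7-methylnaphthalene-1,4-diol | COc1cc(O)c2cc(Cc3ccc(O)c(OC)c3)c(C)c(-c3ccc(O)c(OC)c3)c2c1O | intermediate
12 | larreantin | COC1=CC(=O)c2cc(Cc3ccc(O)c(OC)c3)c(C)c(-c3ccc(O)c(OC)c3)c2C1=O | target

**Step count and risks**
Total step count: 6. Longest linear sequence: 6 steps (from 1).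

Steps most likely to fail:

Step 5. Three processes could divert it: hydride transfer from the doubly activated C5 or C8 positions to the activated aldehyde (aromatization without C–C bond formation); migration of the C6=C7 bond into conjugation before the ene reaction; and methyl transfer from aluminium to the aldehyde. The fallback uses known chemistry, sets out from 8 and 5 and returns at 10, moving the union to the diene stage. Acid-catalysed aldol condensation of 8 with butan-2-one (HCl, AcOH) at the methylene carbon should give (E)-4-(4-acetoxy-3-methoxyphenyl)-3-methylbut-3-en-2-one F1. Tf2O with 2,6-di-tert-butyl-4-methylpyridine in CH2Cl2 should convert it into the dienyl triflate 4-[(1E)-2-methyl-3-(trifluoromethylsulfonyloxy)buta-1,3-dien-1-yl]-2-methoxyphenyl acetate F2. Commercial 2-methoxy-4-methylphenyl acetate is brominated at the benzylic position (NBS, AIBN) to 4-(bromomethyl)-2-methoxyphenyl acetate F3, and Zn dust with LiCl in THF should turn this into (4-acetoxy-3-methoxybenzyl)zinc bromide F4. Negishi coupling of F2 with F4 (Pd(OAc)2, SPhos, THF) should form the same C–CH2 bond and give 4-[(1E)-3-(4-acetoxy-3-methoxybenzyl)-2-methylbuta-1,3-dien-1-yl]-2-methoxyphenyl acetate F5. Diels–Alder reaction with 5 (toluene, 80 °C) should give the benzyl-bearing tetrahydronaphthalenedione F6, Ac2O/pyridine the 6-benzyl-5,8-dihydronaphthalene tetra-acetate F7, and DDQ dehydrogenation of ring B should return to 10.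

Step 3. The cycloaddition could leak to the other regioisomer, because the C2 methyl of the diene opposes the directing effect of the C1 aryl group and the methoxy group polarizes the remote double bond of 5 only weakly. The fallback sets out from 4 and returns at 7, using a removable halogen for regiocontrol. Dakin oxidation of commercial 5-bromovanillin (H2O2, NaOH; then HCl) should give 2-bromo-6-methoxybenzene-1,4-diol F8, and FeCl3 oxidation 2-bromo-6-methoxy-1,4-benzoquinone F9. Diene 4 should add to the brominated double bond with its CH2 terminus on the unsubstituted carbon, giving the 8a-bromo adduct F10. Zn dust in Ac2O/pyridine (reductive debromination to the enolate, O-acetylation, second enolization–acetylation, phenol acetylation) should deliver 7.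

Step 2. Olefination of the phenoxide-deactivated enal could stall, and the free phenolic diene could polymerize on isolation. The fallback sets out from 8 and 2 and returns at 7, carrying the phenol as its acetate and replacing the basic ylide by a non-basic titanium methylene reagent. Wittig reaction of 8 with 2 (toluene, 110 °C) should give (E)-3-(4-acetoxy-3-methoxyphenyl)-2-methylprop-2-enal F11. Methylenation with Zn, CH2Br2 and TiCl4 (THF/CH2Cl2, 0 °C) should give 4-[(1E)-2-methylbuta-1,3-dien-1-yl]-2-methoxyphenyl acetate F12. Diels–Alder reaction with 5 should give the acetylated adduct F13, and Ac2O/pyridine/DMAP should convert it into 7.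

**Further compounds**
F1 | step 5 | (E)-4-(4-acetoxy-3-methoxyphenyl)-3-methylbut-3-en-2-one | CC(=O)/C(C)=C/c1ccc(OC(C)=O)c(OC)c1
F2 | step 5 | 4-[(1E)-2-methyl-3-(trifluoromethylsulfonyloxy)buta-1,3-dien-1-yl]-2-methoxyphenyl acetate | C=C(OS(=O)(=O)C(F)(F)F)/C(C)=C/c1ccc(OC(C)=O)c(OC)c1
F3 | step 5 | 4-(bromomethyl)-2-methoxyphenyl acetate | CC(=O)Oc1ccc(CBr)cc1OC
F4 | step 5 | (4-acetoxy-3-methoxybenzyl)zinc bromide | CC(=O)Oc1ccc(C[Zn]Br)cc1OC
F5 | step 5 | 4-[(1E)-3-(4-acetoxy-3-methoxybenzyl)-2-methylbuta-1,3-dien-1-yl]-2-methoxyphenyl acetate | C=C(Cc1ccc(OC(C)=O)c(OC)c1)/C(C)=C/c1ccc(OC(C)=O)c(OC)c1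
F6 | step 5 | 6-(4-acetoxy-3-methoxybenzyl)-8-(4-acetoxy-3-methoxyphenyl)-2-methoxy-7-methyl-4a,5,8,8a-tetrahydronaphthalene-1,4-dione, racemic, H-4a/H-8/H-8a all cis | COC1=CC(=O)[C@H]2CC(Cc3ccc(OC(C)=O)c(OC)c3)=C(C)[C@@H](c3ccc(OC(C)=O)c(OC)c3)[C@H]2C1=O
F7 | step 5 | 6-(4-acetoxy-3-methoxybenzyl)-8-(4-acetoxy-3-methoxyphenyl)-2-methoxy-7-methyl-5,8-dihydronaphthalene-1,4-diyl diacetate, racemic at C8 | COc1cc(OC(C)=O)c2c(c1OC(C)=O)C(c1ccc(OC(C)=O)c(OC)c1)C(C)=C(Cc1ccc(OC(C)=O)c(OC)c1)C2
F8 | step 3 | 2-bromo-6-methoxybenzene-1,4-diol | COc1cc(O)cc(Br)c1O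
F9 | step 3 | 2-bromo-6-methoxy-1,4-benzoquinone | COC1=CC(=O)C=C(Br)C1=O
F10 | step 3 | 8a-bromo-8-(4-hydroxy-3-methoxyphenyl)-2-methoxy-7-methyl-4a,5,8,8a-tetrahydronaphthalene-1,4-dione, racemic, H-4a/H-8/Br-8a on one face | COC1=CC(=O)[C@H]2CC=C(C)[C@@H](c3ccc(O)c(OC)c3)[C@@]2(Br)C1=O
F11 | step 2 | (E)-3-(4-acetoxy-3-methoxyphenyl)-2-methylprop-2-enal | O=C/C(C)=C/c1ccc(OC(C)=O)c(OC)c1
F12 | step 2 | 4-[(1E)-2-methylbuta-1,3-dien-1-yl]-2-methoxyphenyl acetate | C=C/C(C)=C/c1ccc(OC(C)=O)c(OC)c1
F13 | step 2 | 8-(4-acetoxy-3-methoxyphenyl)-2-methoxy-7-methyl-4a,5,8,8a-tetrahydronaphthalene-1,4-dione, racemic, H-4a/H-8/H-8a all cis | COC1=CC(=O)[C@H]2CC=C(C)[C@@H](c3ccc(OC(C)=O)c(OC)c3)[C@H]2C1=O
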